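**Strategy.** The route rests on disconnecting both exocyclic C–C bonds of the γ-lactone on ring B, C3a–C3H2 and C7a–C1(=O) (phthalide numbering). They are formed together by a three-component aryne coupling. A symmetric 2-substituted 5-chlororesorcinol dibenzyl ether is converted into a 3-benzyloxyaryne. An α-alkoxymethyllithium adds at the aryne carbon remote from the flanking oxygen (the future 7-OH), the aryllithium thus placed beside that oxygen is trapped by CO2, and acid closes the lactone. The symmetry of the precursor and the single flanking oxygen settle the regiochemistry. C4 oxygenation, SNAr onto a 2-fluoroisophthalate (ring A), depsidone lactonisation and deprotection complete the synthesis.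

Key step: step 5

Remarks on the chemistry:
- The target has no stereocentre. The only stereocentre on the route, the acetal carbon of the 1-ethoxyethyl group, is racemic and is removed in step 5.
- Ring B is numbered as 2-benzofuran-1(3H)-one: C1 lactone C=O, C3 CH2, C4 O-aryl, C5 O-acyl, C6 CH2OH, C7 OH. Ring A is the methyl-bearing benzoate ring.
- Simple commercial reagents that contribute atoms stand on the reagent line of their step and carry no compound number.

Step 1
Reactants: 1 4-chloro-2,6-difluorobenzaldehyde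
Product: 2 2,6-bis(benzyloxy)-4-chlorobenzaldehyde
Conditions: BnOH (2.2 equiv), NaH (2.2 equiv), THF/DMF, 0 °C → rt
Reagents that add atoms: benzyl alcohol OCc1ccccc1
Why: Twofold nucleophilic aromatic substitution (SNAr); both fluorides are ortho to the formyl group and should be displaced by benzyl oxide much faster than the para chloride, which is kept as the later aryne leaving group.

Step 2
Reactants: 2 2,6-bis(benzyloxy)-4-chlorobenzaldehyde
Product: 3 [2,6-bis(benzyloxy)-4-chlorophenyl]methanol
Conditions: NaBH4, MeOH/THF, 0 °C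
Reagents that add atoms: none
Why: Hydride reduction of the aldehyde (carbonyl reduction); aryl chloride and benzyl ethers are inert.

Step 3
Reactants: 3 [2,6-bis(benzyloxy)-4-chlorophenyl]methanol
Product: 4 1,3-bis(benzyloxy)-2-(tert-butoxymethyl)-5-chlorobenzene
Conditions: Boc2O (2.3 equiv), Mg(ClO4)2 (10 mol %), CH2Cl2, 40 °C
Reagents that add atoms: di-tert-butyl dicarbonate CC(C)(C)OC(=O)OC(=O)OC(C)(C)C
Why: Lewis-acid-catalysed decarboxylative tert-butyl ether formation via the mixed carbonate; the tert-butyl ether should tolerate organolithiums, base, hydrogenolysis and dilute aqueous acid and fall only to TFA in the last step.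

Step 4
Reactants: 5 (tributylstannyl)methanol
Product: 6 tributyl[(1-ethoxyethoxy)methyl]stannane
Conditions: ethyl vinyl ether, PPTS (cat.), CH2Cl2, 0 °C → rt
Reagents that add atoms: ethyl vinyl ether C=COCC
Why: Acid-catalysed addition of the alcohol to the enol ether (acetal protection as the 1-ethoxyethyl ether), which permits tin–lithium exchange and is removed at pH 1.

Step 5
Reactants: 4 1,3-bis(benzyloxy)-2-(tert-butoxymethyl)-5-chlorobenzene; 6 tributyl[(1-ethoxyethoxy)methyl]stannane
Product: 12 5,7-bis(benzyloxy)-6-(tert-butoxymethyl)-2-benzofuran-1(3H)-one, via alkoxymethyllithium 7 (not isolated), via lithiated chloride 8 (not isolated), via aryne 9 (not isolated), via aryllithium adduct 10 (not isolated), via benzoic acid 11 (not isolated)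
Conditions: sBuLi (1.05 equiv), THF, −78 °C; then 7 (2.5 equiv, from 6 + nBuLi, THF, −78 °C), −78 → −45 °C; CO2 (g), −78 °C → rt; 1 M HCl, THF, rt
Reagents that add atoms: carbon dioxide O=C=O
Why: sBuLi should remove one of the two equivalent protons between Cl and OBn of 4 (directed ortho-lithiation, 8) and loss of LiCl on warming gives aryne 9; 7, made from 6 by tin–lithium exchange, adds to the aryne carbon that carried chlorine, and aryllithium 10 is carboxylated by CO2. The closest known reaction type is the tandem addition of an alkyllithium to a 3-alkoxyaryne with electrophilic trapping by CO2, which gives 2-alkyl-6-alkoxybenzoic acids. On acidification acid 11 loses its acetal and the γ-lactone ring closes by 5-exo-trig attack of the freed hydroxyl on the protonated carboxyl group (lactonisation). No stereocentre is formed, and the racemic acetal centre of the ethoxyethyl group is removed. The step needs regiocontrol only: the symmetry of 4 makes both lithiation sites lead to the same aryne, and its single flanking benzyloxy group directs the carbanion to the distal, unhindered carbon, so that the new aryl anion is stabilised inductively and by chelation next to oxygen, which places CH2 at C3a and CO2 at C7a. The tert-butyl ether and the benzyl ethers should survive the short exposure to 1 M HCl at room temperature.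

Step 6
Reactants: 12 5,7-bis(benzyloxy)-6-(tert-butoxymethyl)-2-benzofuran-1(3H)-one
Product: 13 5,7-bis(benzyloxy)-4-bromo-6-(tert-butoxymethyl)-2-benzofuran-1(3H)-one
Conditions: NBS (1.05 equiv), MeCN, 0 °C → rt, dark
Reagents that add atoms: N-bromosuccinimide O=C1CCC(=O)N1Br
Why: Electrophilic aromatic bromination; C4 is the only free ring position and is ortho and para to the two benzyloxy groups.

Step 7
Reactants: 13 5,7-bis(benzyloxy)-4-bromo-6-(tert-butoxymethyl)-2-benzofuran-1(3H)-one
Product: 15 5,7-bis(benzyloxy)-6-(tert-butoxymethyl)-4-hydroxy-2-benzofuran-1(3H)-one, via ring-opened hydroxy acid 14 (not isolated)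
Conditions: Pd2(dba)3 (2 mol %), tBuXPhos (8 mol %), KOH, 1,4-dioxane/H2O, 100 °C; then 2 M HCl to pH 2, rt
Reagents that add atoms: potassium hydroxide [K+].[OH-]
Why: Pd-catalysed hydroxylation of the aryl bromide (C–O cross-coupling with hydroxide); KOH opens the lactone reversibly to 14, which should relactonise on acidification.

Step 8
Reactants: 16 3-fluoro-5-methylphenol
Product: 17 1-(benzyloxy)-3-fluoro-5-methylbenzene
Conditions: BnBr, K2CO3, DMF, rt
Reagents that add atoms: benzyl bromide BrCc1ccccc1
Why: Williamson ether synthesis on the phenol.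

Step 9
Reactants: 17 1-(benzyloxy)-3-fluoro-5-methylbenzene
Product: 19 tert-butyl 2-(benzyloxy)-6-fluoro-4-methylbenzoate, via aryllithium 18 (not isolated)
Conditions: sBuLi, THF, −78 °C; then Boc2O, −78 °C → rt
Reagents that add atoms: di-tert-butyl dicarbonate CC(C)(C)OC(=O)OC(=O)OC(C)(C)C
Why: Directed ortho-lithiation at the position flanked by F and OBn followed by acylation with Boc2O to the tert-butyl ester; the ortho-fluoro aryllithium is stable at −78 °C.

Step 10
Reactants: 19 tert-butyl 2-(benzyloxy)-6-fluoro-4-methylbenzoate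
Product: 21 1-benzyl 3-tert-butyl 4-(benzyloxy)-2-fluoro-6-methylbenzene-1,3-dicarboxylate, via aryllithium 20 (not isolated)
Conditions: LiTMP (1.2 equiv, from 2,2,6,6-tetramethylpiperidine + nBuLi), THF, −78 °C; then ClCO2Bn, −78 °C
Reagents that add atoms: benzyl chloroformate O=C(Cl)OCc1ccccc1
Why: Directed ortho-metalation with the hindered amide base at the ring position next to fluorine (the twisted, di-ortho-substituted ester should not stabilise a benzylic anion at the para methyl group), then acylation with the chloroformate.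

Step 11
Reactants: 15 5,7-bis(benzyloxy)-6-(tert-butoxymethyl)-4-hydroxy-2-benzofuran-1(3H)-one; 21 1-benzyl 3-tert-butyl 4-(benzyloxy)-2-fluoro-6-methylbenzene-1,3-dicarboxylate
Product: 22 1-benzyl 3-tert-butyl 4-(benzyloxy)-2-{[5,7-bis(benzyloxy)-6-(tert-butoxymethyl)-1-oxo-1,3-dihydro-2-benzofuran-4-yl]oxy}-6-methylbenzene-1,3-dicarboxylate
Conditions: Cs2CO3, DMSO (degassed), 80 °C
Reagents that add atoms: none
Why: SNAr; the fluoride of 21 is flanked by two ester groups and should be displaced by the caesium phenoxide of 15, the only free hydroxyl of ring B, so that the ether oxygen is fixed at C4.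

Step 12
Reactants: 22 the tetrabenzyl diaryl ether of step 11
Product: 23 3-(tert-butoxycarbonyl)-2-{[6-(tert-butoxymethyl)-5,7-dihydroxy-1-oxo-1,3-dihydro-2-benzofuran-4-yl]oxy}-4-hydroxy-6-methylbenzoic acid
Conditions: H2 (1 atm), 10 % Pd/C, EtOAc/EtOH, rt
Reagents that add atoms: none
Why: Hydrogenolysis of the three aryl benzyl ethers and the benzyl ester; tert-butyl ester, tert-butyl ether, lactone and diaryl ether should be kept.

Step 13
Reactants: 23 the seco acid of step 12
Product: 24 protected depsidone (the target with its carboxylic acid as tert-butyl ester and its primary alcohol as tert-butyl ether)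
Conditions: EDC·HCl, DMAP, CH2Cl2 (2 mM), rt
Reagents that add atoms: none
Why: Carbodiimide-mediated lactonisation (Steglich esterification) at high dilution; only the 5-OH of ring B, ortho to the diaryl ether oxygen, can reach the activated carboxyl group (seven-membered ring), while the 7-OH and the ring-A hydroxyl are hydrogen-bonded to carbonyl groups and out of reach.

Step 14
Reactants: 24 protected depsidone
Product: 25 Conneotricone
Conditions: TFA/CH2Cl2 (1:2), H2O (2 %), 0 °C → rt; aqueous MeOH work-up
Reagents that add atoms: none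
Why: Acidolysis of the tert-butyl ester and the tert-butyl ether (E1 loss of the tert-butyl cation); the aryl ester and the lactone are stable to acid.

**Compound list**

1 | 4-chloro-2,6-difluorobenzaldehyde | O=Cc1c(F)cc(Cl)cc1F | starting material
2 | 2,6-bis(benzyloxy)-4-chlorobenzaldehyde | O=Cc1c(OCc2ccccc2)cc(Cl)cc1OCc1ccccc1 | intermediate
3 | [2,6-bis(benzyloxy)-4-chlorophenyl]methanol | OCc1c(OCc2ccccc2)cc(Cl)cc1OCc1ccccc1 | intermediate
4 | 1,3-bis(benzyloxy)-2-(tert-butoxymethyl)-5-chlorobenzene | CC(C)(C)OCc1c(OCc2ccccc2)cc(Cl)cc1OCc1ccccc1 | intermediate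
5 | (tributylstannyl)methanol | CCCC[Sn](CCCC)(CCCC)CO | starting material
6 | tributyl[(1-ethoxyethoxy)methyl]stannane (racemic) | CCCC[Sn](CCCC)(CCCC)COC(C)OCC | intermediate
7 | [(1-ethoxyethoxy)methyl]lithium (racemic, not isolated) | [Li]COC(C)OCC | intermediate
8 | [2,4-bis(benzyloxy)-3-(tert-butoxymethyl)-6-chlorophenyl]lithium (not isolated) | [Li]c1c(Cl)cc(OCc2ccccc2)c(COC(C)(C)C)c1OCc1ccccc1 | intermediate
9 | 3,5-bis(benzyloxy)-4-(tert-butoxymethyl)benzyne (not isolated) | C1#CC(OCc2ccccc2)=C(COC(C)(C)C)C(OCc2ccccc2)=C1 | intermediate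
10 | {2,4-bis(benzyloxy)-3-(tert-butoxymethyl)-6-[(1-ethoxyethoxy)methyl]phenyl}lithium (not isolated) | [Li]c1c(COC(C)OCC)cc(OCc2ccccc2)c(COC(C)(C)C)c1OCc1ccccc1 | intermediate
11 | 2,4-bis(benzyloxy)-3-(tert-butoxymethyl)-6-[(1-ethoxyethoxy)methyl]benzoic acid (not isolated) | OC(=O)c1c(COC(C)OCC)cc(OCc2ccccc2)c(COC(C)(C)C)c1OCc1ccccc1 | intermediate
12 | 5,7-bis(benzyloxy)-6-(tert-butoxymethyl)-2-benzofuran-1(3H)-one | O=C1OCc2cc(OCc3ccccc3)c(COC(C)(C)C)c(OCc3ccccc3)c12 | intermediate
13 | 5,7-bis(benzyloxy)-4-bromo-6-(tert-butoxymethyl)-2-benzofuran-1(3H)-one | O=C1OCc2c(Br)c(OCc3ccccc3)c(COC(C)(C)C)c(OCc3ccccc3)c12 | intermediate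
14 | 2,4-bis(benzyloxy)-3-(tert-butoxymethyl)-5-hydroxy-6-(hydroxymethyl)benzoic acid (potassium salt in the flask, not isolated) | OC(=O)c1c(CO)c(O)c(OCc2ccccc2)c(COC(C)(C)C)c1OCc1ccccc1 | intermediate
15 | 5,7-bis(benzyloxy)-6-(tert-butoxymethyl)-4-hydroxy-2-benzofuran-1(3H)-one | O=C1OCc2c(O)c(OCc3ccccc3)c(COC(C)(C)C)c(OCc3ccccc3)c12 | intermediate
16 | 3-fluoro-5-methylphenol | Cc1cc(O)cc(F)c1 | starting material
17 | 1-(benzyloxy)-3-fluoro-5-methylbenzene | Cc1cc(F)cc(OCc2ccccc2)c1 | intermediate
18 | [2-(benzyloxy)-6-fluoro-4-methylphenyl]lithium (not isolated) | [Li]c1c(F)cc(C)cc1OCc1ccccc1 | intermediate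
19 | tert-butyl 2-(benzyloxy)-6-fluoro-4-methylbenzoate | CC(C)(C)OC(=O)c1c(F)cc(C)cc1OCc1ccccc1 | intermediate
20 | [4-(benzyloxy)-3-(tert-butoxycarbonyl)-2-fluoro-6-methylphenyl]lithium (not isolated) | [Li]c1c(C)cc(OCc2ccccc2)c(C(=O)OC(C)(C)C)c1F | intermediate
21 | 1-benzyl 3-tert-butyl 4-(benzyloxy)-2-fluoro-6-methylbenzene-1,3-dicarboxylate | Cc1cc(OCc2ccccc2)c(C(=O)OC(C)(C)C)c(F)c1C(=O)OCc1ccccc1 | intermediate
22 | 1-benzyl 3-tert-butyl 4-(benzyloxy)-2-{[5,7-bis(benzyloxy)-6-(tert-butoxymethyl)-1-oxo-1,3-dihydro-2-benzofuran-4-yl]oxy}-6-methylbenzene-1,3-dicarboxylate | Cc1cc(OCc2ccccc2)c(C(=O)OC(C)(C)C)c(Oc2c3COC(=O)c3c(OCc3ccccc3)c(COC(C)(C)C)c2OCc2ccccc2)c1C(=O)OCc1ccccc1 | intermediate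
23 | 3-(tert-butoxycarbonyl)-2-{[6-(tert-butoxymethyl)-5,7-dihydroxy-1-oxo-1,3-dihydro-2-benzofuran-4-yl]oxy}-4-hydroxy-6-methylbenzoic acid | Cc1cc(O)c(C(=O)OC(C)(C)C)c(Oc2c3COC(=O)c3c(O)c(COC(C)(C)C)c2O)c1C(=O)O | intermediate
24 | protected depsidone: target with CO2tBu on ring A and CH2OtBu at C6 of ring B | Cc1cc(O)c(C(=O)OC(C)(C)C)c2c1C(=O)Oc1c(COC(C)(C)C)c(O)c3c(c1O2)COC3=O | intermediate
25 | Conneotricone | Cc1cc(O)c(C(=O)O)c2c1C(=O)Oc1c(CO)c(O)c3c(c1O2)COC3=O | target

**Step count.** Total: 14 steps. Longest linear sequence: 10 steps (1, 2, 3, 5, 6, 7, 11, 12, 13, 14).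

**Steps most likely to fail**

1. Step 5. The α-alkoxymethyllithium may decompose or be protonated before the aryne is released. Lithiated chloride 8 may add to the aryne (biaryl formation). A proton may shift from a benzylic OCH2Ph group to aryllithium 10, followed by Wittig rearrangement. Fallback, from 4 back to 12: chloride 4 is hydroxymethylated by Suzuki–Miyaura coupling with potassium (acetoxymethyl)trifluoroborate (Pd(OAc)2, RuPhos, Na2CO3, dioxane/H2O, 100 °C; the acetate is cleaved in the basic medium) to give [3,5-bis(benzyloxy)-4-(tert-butoxymethyl)phenyl]methanol F1. The lithium alkoxide of F1 then directs ortho-lithiation (nBuLi, 2.2 equiv, TMEDA, THF, 0 °C) to the position between CH2OLi and OBn, the only kind of free ring position. Carboxylation with CO2 and work-up with 1 M HCl should give phthalide 12.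

2. Step 11. The substitution may be slow because both activating esters are twisted out of the ring plane and the ether formed is tetra-ortho-substituted. Prolonged heating invites ester exchange and oxidation of the electron-rich phenoxide. Fallback, from 19 and 15 back to 23: aryllithium 20 (from 19 as in step 10) is quenched with DMF to give tert-butyl 6-(benzyloxy)-2-fluoro-3-formyl-4-methylbenzoate F2, whose coplanar formyl group activates the fluoride far more strongly. SNAr of 15 on F2 (K2CO3, DMF, 60 °C) should give the aldehyde diaryl ether F3. Pinnick oxidation (NaClO2, NaH2PO4, 2-methyl-2-butene, tBuOH/H2O) gives the carboxylic acid F4. Hydrogenolysis of its three benzyl ethers (H2, Pd/C) leads to seco acid 23.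

3. Step 10. Deprotonation may occur at the wrong site (the methyl group or the ring position beside OBn), and aryllithium 20 may lose LiF to give an aryne. Fallback, from 19 back to 21: electrophilic bromination of 19 (NBS, MeCN) para to the benzyloxy group should give tert-butyl 6-(benzyloxy)-3-bromo-2-fluoro-4-methylbenzoate F5. Pd-catalysed alkoxycarbonylation (Pd(OAc)2, Xantphos, CO 1 atm, BnOH, Et3N, toluene, 90 °C) then gives diester 21.

**Further compounds**

F1 | step 5 | [3,5-bis(benzyloxy)-4-(tert-butoxymethyl)phenyl]methanol | OCc1cc(OCc2ccccc2)c(COC(C)(C)C)c(OCc2ccccc2)c1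
F2 | step 11 | tert-butyl 6-(benzyloxy)-2-fluoro-3-formyl-4-methylbenzoate | Cc1cc(OCc2ccccc2)c(C(=O)OC(C)(C)C)c(F)c1C=O
F3 | step 11 | tert-butyl 6-(benzyloxy)-2-{[5,7-bis(benzyloxy)-6-(tert-butoxymethyl)-1-oxo-1,3-dihydro-2-benzofuran-4-yl]oxy}-3-formyl-4-methylbenzoate | Cc1cc(OCc2ccccc2)c(C(=O)OC(C)(C)C)c(Oc2c3COC(=O)c3c(OCc3ccccc3)c(COC(C)(C)C)c2OCc2ccccc2)c1C=O
F4 | step 11 | 4-(benzyloxy)-2-{[5,7-bis(benzyloxy)-6-(tert-butoxymethyl)-1-oxo-1,3-dihydro-2-benzofuran-4-yl]oxy}-3-(tert-butoxycarbonyl)-6-methylbenzoic acid | Cc1cc(OCc2ccccc2)c(C(=O)OC(C)(C)C)c(Oc2c3COC(=O)c3c(OCc3ccccc3)c(COC(C)(C)C)c2OCc2ccccc2)c1C(=O)O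
F5 | step 10 | tert-butyl 6-(benzyloxy)-3-bromo-2-fluoro-4-methylbenzoate | Cc1cc(OCc2ccccc2)c(C(=O)OC(C)(C)C)c(F)c1Br
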